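**Retrosynthetic overview**
- The last operation closes both heterocycles at once. A masked salicylaldehyde (an isochroman lactol) condenses at C3 of 4-hydroxy-6-[(2S)-2-hydroxypropyl]-2-pyrone; the ortho phenol then opens the pyrone (coumarin lactone ring), and the freed δ-hydroxy-β-diketone cyclodehydrates (dihydropyranone ring).
- The lactol comes from the resorcinol triol by side-chain-tethered orthoformate formylation; the triol comes from its dimethyl ether.
- The (2S,3R) side chain comes from Mitsunobu inversion of the (2R,3R) alcohol, made by anti opening of (2R,3R)-2,3-dimethyloxirane with an aryl Grignard reagent; the aryl bromide comes from 2-bromo-4,6-dimethoxybenzaldehyde (CHO to CH3).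
- The pyrone comes from the dianion of methyl acetoacetate and ethyl (S)-3-hydroxybutanoate (Claisen acylation, lactonization).
- Ring order: the benzene ring is bought; the temporary isochroman lactol ring and the pyrone ring are made first in separate branches; both are opened as the coumarin lactone ring and then the dihydropyranone ring form in the final flask.

Assumption: the lactol is written as one ring-chain tautomer with C1 left undefined (anomeric mixture, destroyed in the last step); (2R,3R)-2,3-dimethyloxirane is taken as a catalogue item (otherwise two steps from fermentation-derived (2R,3R)-butane-2,3-diol).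

**Route**

Step 1
Reactants: 1 2-bromo-4,6-dimethoxybenzaldehyde
Product: 2 1-bromo-3,5-dimethoxy-2-methylbenzene
Conditions: Et3SiH (3 equiv), TFA, CH2Cl2, 0 °C to rt
Reagents that add atoms: none
Why: Ionic hydrogenation (Kursanov–Parnes reduction): the ortho and para methoxy groups stabilise the benzylic cation, which takes hydride from Et3SiH twice, so CHO becomes CH3 while the aryl bromide and the ethers are untouched.

Step 2
Reactants: 2 1-bromo-3,5-dimethoxy-2-methylbenzene; 3 (2R,3R)-2,3-dimethyloxirane
Product: 5 (2R,3R)-3-(3,5-dimethoxy-2-methylphenyl)butan-2-ol, via arylmagnesium bromide 4 (not isolated)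
Conditions: Mg, THF, reflux; then 3, CuBr·SMe2 (10 mol %), THF, −30 °C to rt; aq NH4Cl
Reagents that add atoms: none
Why: Copper-catalysed SN2 opening of the C2-symmetric trans-epoxide by the aryl Grignard reagent; both epoxide carbons are equivalent and backside attack inverts the attacked carbon, so only the (2R,3R) alcohol forms (benzylic centre set as R here, carbinol centre still R from the epoxide).

Step 3
Reactants: 5 (2R,3R)-3-(3,5-dimethoxy-2-methylphenyl)butan-2-ol
Product: 7 (2S,3R)-3-(3,5-dimethoxy-2-methylphenyl)butan-2-ol, via inverted 4-nitrobenzoate 6 (not isolated)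
Conditions: 4-O2NC6H4CO2H (1.2 equiv), PPh3, DIAD, THF, 0 °C to rt; then K2CO3 (0.5 equiv), MeOH, rt
Reagents that add atoms: 4-nitrobenzoic acid, O=C(O)c1ccc(cc1)[N+](=O)[O-] (its oxygen becomes the hydroxyl oxygen of 7)
Why: Mitsunobu inversion: SN2 displacement of the alkoxyphosphonium by 4-nitrobenzoate turns the carbinol carbon from R to S without touching the benzylic centre, and carbonate-catalysed methanolysis (acyl–oxygen cleavage) frees the (2S,3R) alcohol.

Step 4
Reactants: 7 (2S,3R)-3-(3,5-dimethoxy-2-methylphenyl)butan-2-ol
Product: 8 (2S,3R)-3-(3,5-dihydroxy-2-methylphenyl)butan-2-ol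
Conditions: BBr3 (4 equiv), CH2Cl2, −78 to 0 °C; then MeOH, H2O
Reagents that add atoms: none
Why: Lewis acid ether cleavage: BBr3 coordinates each methoxy oxygen and bromide removes the methyl group by SN2, while the secondary alcohol is held as a borate ester and returned on hydrolysis, so neither stereocentre is involved.

Step 5
Reactants: 8 (2S,3R)-3-(3,5-dihydroxy-2-methylphenyl)butan-2-ol
Product: 10 (3S,4R)-3,4,5-trimethyl-3,4-dihydro-1H-isochromene-1,6,8-triol, via 1-ethoxy acetal 9 (not isolated)
Conditions: HC(OEt)3 (3 equiv), TsOH·H2O (10 mol %), THF, 0 °C to rt; then 1 M aq HCl, rt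
Reagents that add atoms: triethyl orthoformate, CCOC(OCC)OCC (adds C1); water, O (adds the lactol hydroxyl oxygen)
Why: Oxa-Pictet–Spengler-type formylation: the side-chain hydroxyl exchanges into the orthoformate and the derived dialkoxycarbenium ion is delivered through a six-membered transition state to the only free ring position next to the side chain (also para to a phenol); aqueous acid then hydrolyses the ethoxy acetal to the lactol, the ring-chain tautomer of the salicylaldehyde, with C3 and C4 as spectators.

Step 6
Reactants: 11 methyl acetoacetate; 12 ethyl (S)-3-hydroxybutanoate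
Product: 14 4-hydroxy-6-[(2S)-2-hydroxypropyl]-2H-pyran-2-one, via hydroxy dioxo ester 13 (not isolated)
Conditions: 11 (3.5 equiv), LDA (7 equiv), THF, 0 °C; 12, −78 to 0 °C; aq HCl, excess 11 removed in vacuo; then DBU, toluene, 90 °C; aq HCl
Reagents that add atoms: none
Why: Claisen-type γ-acylation of the dianion of methyl acetoacetate (Weiler dianion) by the hydroxy ester, whose hydroxyl is carried as the lithium alkoxide at the cost of one extra equivalent of dianion, followed by DBU-mediated lactonization of the 3,5-dioxo ester (enolate oxygen onto the ester) to the 4-hydroxy-2-pyrone; the chiral-pool carbinol centre is never touched.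

Step 7
Reactants: 10 (3S,4R)-3,4,5-trimethyl-3,4-dihydro-1H-isochromene-1,6,8-triol; 14 4-hydroxy-6-[(2S)-2-hydroxypropyl]-2H-pyran-2-one (1.2 equiv)
Product: 17 7-hydroxy-5-[(2R,3S)-3-hydroxybutan-2-yl]-6-methyl-3-[(2S)-2-methyl-4-oxo-3,4-dihydro-2H-pyran-6-yl]-2H-chromen-2-one (target), via Knoevenagel adduct 15 (not isolated), via acylcoumarin diketone 16 (not isolated)
Conditions: piperidine (20 mol %), AcOH (20 mol %), EtOH, 70 °C; then TsOH·H2O (0.5 equiv), rt to 40 °C
Reagents that add atoms: none
Why: Proposed new method: the lactol reacts through its open aldehyde (iminium) form with C3 of the pyrone, the only nucleophilic carbon of that partner, to give 15; the ortho phenol then attacks the pyrone C2 carbonyl and expels the C6 enolate, which opens the pyrone and closes the coumarin lactone (16); acid then closes the side-chain hydroxyl onto the coumarin-bound ketone (hemiketal, loss of water) to the dihydropyranone. Off-path oxa-Michael adducts of the side-chain alcohol (1-pyronyl isochroman) are reversible and drain to the irreversible coumarin, and no bond to any of the three stereocentres is broken. The closest known reactions are the piperidine-catalysed condensation of salicylaldehydes with 4-hydroxy-6-methyl-2-pyrone to 3-acetoacetylcoumarins (Knoevenagel, then translactonization) and the acid cyclodehydration of δ-hydroxy-β-diketones to 2,3-dihydro-4-pyranones.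

**Compound list**
1 | 2-bromo-4,6-dimethoxybenzaldehyde | COc1cc(OC)c(C=O)c(Br)c1 | starting material
2 | 1-bromo-3,5-dimethoxy-2-methylbenzene | COc1cc(OC)c(C)c(Br)c1 | intermediate
3 | (2R,3R)-2,3-dimethyloxirane | C[C@H]1O[C@@H]1C | starting material
4 | (3,5-dimethoxy-2-methylphenyl)magnesium bromide | COc1cc(OC)c(C)c([Mg]Br)c1 | intermediate (not isolated)
5 | (2R,3R)-3-(3,5-dimethoxy-2-methylphenyl)butan-2-ol | COc1cc(OC)c(C)c(c1)[C@@H](C)[C@@H](C)O | intermediate
6 | (2S,3R)-3-(3,5-dimethoxy-2-methylphenyl)butan-2-yl 4-nitrobenzoate | COc1cc(OC)c(C)c(c1)[C@@H](C)[C@H](C)OC(=O)c1ccc(cc1)[N+](=O)[O-] | intermediate (not isolated)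
7 | (2S,3R)-3-(3,5-dimethoxy-2-methylphenyl)butan-2-ol | COc1cc(OC)c(C)c(c1)[C@@H](C)[C@H](C)O | intermediate
8 | (2S,3R)-3-(3,5-dihydroxy-2-methylphenyl)butan-2-ol | Cc1c(O)cc(O)cc1[C@@H](C)[C@H](C)O | intermediate
9 | (3S,4R)-1-ethoxy-3,4,5-trimethyl-3,4-dihydro-1H-isochromene-6,8-diol (C1 mixture) | Cc1c(O)cc(O)c2c1[C@@H](C)[C@H](C)OC2OCC | intermediate (not isolated)
10 | (3S,4R)-3,4,5-trimethyl-3,4-dihydro-1H-isochromene-1,6,8-triol (lactol, C1 mixture) | Cc1c(O)cc(O)c2c1[C@@H](C)[C@H](C)OC2O | intermediate
11 | methyl acetoacetate | CC(=O)CC(=O)OC | starting material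
12 | ethyl (S)-3-hydroxybutanoate | C[C@H](O)CC(=O)OCC | starting material
13 | methyl (7S)-7-hydroxy-3,5-dioxooctanoate | C[C@H](O)CC(=O)CC(=O)CC(=O)OC | intermediate (not isolated)
14 | 4-hydroxy-6-[(2S)-2-hydroxypropyl]-2H-pyran-2-one | C[C@H](O)CC1=CC(O)=CC(=O)O1 | intermediate
15 | 3-({2,4-dihydroxy-6-[(2R,3S)-3-hydroxybutan-2-yl]-5-methylphenyl}methylidene)-6-[(2S)-2-hydroxypropyl]-2H-pyran-2,4(3H)-dione | Cc1c(O)cc(O)c(C=C2C(=O)C=C(C[C@H](C)O)OC2=O)c1[C@@H](C)[C@H](C)O | intermediate (not isolated)
16 | 7-hydroxy-5-[(2R,3S)-3-hydroxybutan-2-yl]-3-[(5S)-5-hydroxy-3-oxohexanoyl]-6-methyl-2H-chromen-2-one | Cc1c(O)cc2oc(=O)c(C(=O)CC(=O)C[C@H](C)O)cc2c1[C@@H](C)[C@H](C)O | intermediate (not isolated)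
17 | 7-hydroxy-5-[(2R,3S)-3-hydroxybutan-2-yl]-6-methyl-3-[(2S)-2-methyl-4-oxo-3,4-dihydro-2H-pyran-6-yl]-2H-chromen-2-one | Cc1c(O)cc2oc(=O)c(C3=CC(=O)C[C@H](C)O3)cc2c1[C@@H](C)[C@H](C)O | target

**Step count and risks**

Total steps: 7. Longest linear sequence: 6 (steps 1, 2, 3, 4, 5, 7); step 6 is a one-step side branch.

Steps most likely to fail:

Step 7. The cascade may stall at the reversible isochroman oxa-Michael adduct, or the hindered, electron-rich lactol may condense too slowly and dimerise through its quinone methide. The fallback reverses the order of ring formation in the same flask. It sets out from 13 (crude, taken before the DBU treatment of step 6) and 10. Compound 13 is stirred with TsOH·H2O in CH2Cl2 at rt, which closes the pyranone first and gives methyl 2-[(2S)-2-methyl-4-oxo-3,4-dihydro-2H-pyran-6-yl]acetate F1. Without isolation the solvent is changed to EtOH, 10 and piperidinium acetate are added, and heating at 70 °C brings about Knoevenagel condensation at the ester-activated vinylogous methylene and lactonization by the ortho phenol. This comes back to the route at 17.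

Step 5. Intermolecular formylation between the two hydroxyls can compete, and unreacted 8 can attack the ionised product to give dimers. The fallback introduces the formyl carbon before the phenols are unmasked. It sets out from 7, which with HC(OMe)3 and TMSOTf in CH2Cl2 at −20 °C closes through the side-chain oxygen to (3S,4R)-1,6,8-trimethoxy-3,4,5-trimethyl-3,4-dihydro-1H-isochromene F2; here no quinone methide can form. BBr3 (CH2Cl2, −78 to 0 °C) followed by aqueous work-up then cleaves both aryl methyl ethers and the acetal. This comes back to the route at 10, bypassing 8 and 9.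

Step 6. The lithium alkoxide of 12 may be acylated sluggishly or be enolised by the dianion. The fallback changes the acyl donor. It sets out from 12, which with MeNHOMe·HCl and i-PrMgCl in THF at −20 °C gives (3S)-3-hydroxy-N-methoxy-N-methylbutanamide F3. Its chelated tetrahedral adduct with the dianion of 11 (THF, −78 to 0 °C) survives until the acid quench. This comes back to the route at 13, which is carried on with DBU as in step 6.

**Further compounds**
F1 | step 7 | methyl 2-[(2S)-2-methyl-4-oxo-3,4-dihydro-2H-pyran-6-yl]acetate | COC(=O)CC1=CC(=O)C[C@H](C)O1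
F2 | step 5 | (3S,4R)-1,6,8-trimethoxy-3,4,5-trimethyl-3,4-dihydro-1H-isochromene (C1 mixture) | Cc1c(OC)cc(OC)c2c1[C@@H](C)[C@H](C)OC2OC
F3 | step 6 | (3S)-3-hydroxy-N-methoxy-N-methylbutanamide | C[C@H](O)CC(=O)N(C)OC
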